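(The numbers in the tables were computed from invented constants, noise included.)

**The ledger.** Follow each mole of partner through the earlier runs and enter where it went.

all flasks: substrate 0.73 M

| charge | partner | second reagent | remark | time |
|---|---|---|---|---|
| birch | 0.29 M (in portions, 4) | 0.73 M | run made earlier; portions every 30 s |  |
| cedar | 0.44 M (in portions, 4) | 0.73 M | run made earlier; portions every 30 s |  |
| flask | 0.584 M (in portions, 4) | 0.730 M | the portions of partner follow each other after 30 s, the first at the start | 1.5 h |

| run | time / min | substrate / % | target / % |
|---|---|---|---|
| birch | 4.00 | 65.2 | 25.4 |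
| birch | 6.00 | 61.2 | 34.0 |
| birch | 10.0 | 60.9 | 37.6 |
| birch | 15.0 | 59.7 | 39.0 |
| birch | 25.0 | 60.3 | 40.1 |
| birch | 40.0 | 59.8 | 40.1 |
| birch | 50.0 | 61.1 | 39.3 |
| cedar | 3.00 | 55.2 | 25.8 |
| cedar | 8.00 | 41.5 | 51.3 |
| cedar | 15.0 | 40.3 | 59.5 |
| cedar | 25.0 | 39.1 | 59.9 |
| cedar | 30.0 | 39.9 | 60.4 |
| cedar | 40.0 | 40.4 | 60.8 |
| cedar | 50.0 | 39.9 | 60.6 |

(scatter of a reading: 0.5 percentage points)

1. which holds at 1.5 h: what has brought the reaction to rest, or that it has not come to rest (it is still moving / the second reagent has run out first / the partner has run out first / all of the substrate has reacted)
2. part of the substrate gone at 1.5 h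
3. the target standing at 1.5 h, as a percentage of the substrate charged

**Substrate taken.** At 25.0 min the birch run had lost 39.7 % of its substrate, and its partner charge was 39.7 % of its substrate charge. At 30.0 min the cedar run gave 60.1 % against 60.3 %. So I entered one mole of substrate taken per mole of partner. For the flask, c(partner)/c(substrate) gave 80.0 %; I called this the partner ceiling, the share of the charged substrate that the charged partner can take one to one. I took partner as the limiting reagent of the flask, because c(partner) stood below c(substrate).

**Held in transit.** The early books fell short by 9.40 % in the birch run at 4.00 min and by 19.0 % in the cedar run at 3.00 min. I entered that gap as an unseen intermediate. In the cedar run, substrate and target summed to 99.8 % by 15.0 min, so the entry had passed on to target.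

**Closing the books.** In the flask, c(second reagent) of 0.730 M stood above the 0.584 M of partner, so it could pay one to one. The 1.5 h allowed was 6.00 times the 15.0 min by which the cedar books had closed, though one-to-one payment left the flask 0.146 M of second reagent over, against 0.290 M in the cedar run. I therefore put both conversion and target at the ceiling, with 0.146 M of substrate left standing.

The forecast said that the partner has run out first, with 80 % conversion and 79.8 % target: "the partner limits".

**The flask.** In the flask, the partner has run out first, with 80.0 % conversion and 80.0 % target against the ceiling of 80.0 %; at 1.50 h partner stood at 0 % of its charge and second reagent at 18.4 % of its own.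

    second reagent → decomposition product (k = 1.20 × 10⁻⁵ /s)
    substrate + partner → intermediate (k = 0.0210 /M/s)
    second reagent + intermediate → target (k = 0.0170 /M/s)

With 0.44 M of substrate instead, the same ratio reads 133 %, with c(partner) above c(substrate). That neighbour flask ended with 100 % conversion, and its substrate, not its partner, ran out first, at 0 % left, with partner at 25 % of its charge.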